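The flavanone ring C is cut between the CH2 (C3) and the carbonyl carbon (C4): the ketone and the C2–H bond are read as a formyl C–H added across an aryl enol ether. An enantioselective rhodium-catalysed intramolecular alkene hydroacylation closes ring C in a 6-endo sense, forms C3–C4 and sets the only stereocentre, C2 (S), in one isomerisation step. It exploits the fact that C2 carries both ring oxygen O1 and ring B, so that its planar precursor is a 1,1-disubstituted vinyl ether of a salicylaldehyde. That achiral precursor already holds the benzylated luteolin-type flavone and the diaryl ether, joined by an Ullmann coupling; hydrogenolysis then ends the route.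

Key step: step 8

Remark: 2,6-dihydroxy-4-methoxybenzaldehyde, 2-bromo-1-(4-iodophenyl)ethan-1-one, 1-[2,4-bis(benzyloxy)-6-hydroxyphenyl]ethan-1-one and 4-(benzyloxy)-3-hydroxybenzaldehyde are taken as catalogue compounds; the ligand enantiomer that leads to 13 in the key step is assigned by a test reaction.

Step 1
Reactants: 1 2,6-dihydroxy-4-methoxybenzaldehyde
Product: 2 2-(benzyloxy)-6-hydroxy-4-methoxybenzaldehyde
Conditions: BnBr (1.0 equiv), K2CO3 (1.1 equiv), DMF, 0 °C to rt
Reagents that add atoms: benzyl bromide, BrCc1ccccc1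
Why: Williamson etherification of a symmetric bis-phenol, in which the remaining OH of the mono-ether is locked in a hydrogen bond to the formyl group and should react more slowly, so that the mono-benzyl ether should dominate.

Step 2
Reactants: 3 2-bromo-1-(4-iodophenyl)ethan-1-one
Product: 4 racemic 2-bromo-1-(4-iodophenyl)ethan-1-ol
Conditions: NaBH4, MeOH, 0 °C; aq. NH4Cl quench
Reagents that add atoms: none
Why: Borohydride reduction of an α-bromo ketone, kept cold and quenched under mildly acidic conditions so that the bromohydrin does not close to the epoxide; the racemic stereocentre is removed in step 4.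

Step 3
Reactants: 2 2-(benzyloxy)-6-hydroxy-4-methoxybenzaldehyde; 4 racemic 2-bromo-1-(4-iodophenyl)ethan-1-ol
Product: 5 racemic 2-(benzyloxy)-6-[2-bromo-1-(4-iodophenyl)ethoxy]-4-methoxybenzaldehyde
Conditions: PPh3, DIAD, THF, 0 °C to rt
Reagents that add atoms: none
Why: Mitsunobu etherification, in which the acidic salicylaldehyde-type phenol should displace the secondary benzylic oxyphosphonium in an SN2 step without touching the formyl group or the primary bromide.

Step 4
Reactants: 5 racemic 2-(benzyloxy)-6-[2-bromo-1-(4-iodophenyl)ethoxy]-4-methoxybenzaldehyde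
Product: 6 2-(benzyloxy)-6-{[1-(4-iodophenyl)ethenyl]oxy}-4-methoxybenzaldehyde
Conditions: t-BuOK (1.2 equiv), THF, −20 to 0 °C; chromatography on Et3N-deactivated silica
Reagents that add atoms: none
Why: E2 dehydrobromination, in which the only β-hydrogen is the benzylic, oxygen-bearing one, so that the bulky base should give the 1-aryloxy-1-arylethene as the sole alkene while the non-enolisable aldehyde survives.

Step 5
Reactants: 7 1-[2,4-bis(benzyloxy)-6-hydroxyphenyl]ethan-1-one; 8 4-(benzyloxy)-3-hydroxybenzaldehyde
Product: 9 (E)-1-[2,4-bis(benzyloxy)-6-hydroxyphenyl]-3-[4-(benzyloxy)-3-hydroxyphenyl]prop-2-en-1-one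
Conditions: KOH (excess), EtOH/THF, rt; then aq. HCl
Reagents that add atoms: none
Why: Claisen–Schmidt aldol condensation, in which E1cB dehydration under thermodynamic control should give the E-chalcone and excess base compensates for the phenoxide-deactivated aldehyde.

Step 6
Reactants: 9 (E)-1-[2,4-bis(benzyloxy)-6-hydroxyphenyl]-3-[4-(benzyloxy)-3-hydroxyphenyl]prop-2-en-1-one
Product: 11 5,7-bis(benzyloxy)-2-[4-(benzyloxy)-3-hydroxyphenyl]-4H-chromen-4-one, via racemic flavanone 10 (not isolated)
Conditions: I2 (10 mol%), DMSO, 120 °C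
Reagents that add atoms: none
Why: Iodine/DMSO oxidative cyclisation of a 2'-hydroxychalcone, in which oxa-Michael closure to the flavanone, α-iodination and loss of HI should give the flavone while DMSO reoxidises HI to I2.

Step 7
Reactants: 11 5,7-bis(benzyloxy)-2-[4-(benzyloxy)-3-hydroxyphenyl]-4H-chromen-4-one; 6 2-(benzyloxy)-6-{[1-(4-iodophenyl)ethenyl]oxy}-4-methoxybenzaldehyde
Product: 12 2-(benzyloxy)-6-[(1-{4-[2-(benzyloxy)-5-(5,7-bis(benzyloxy)-4-oxo-4H-chromen-2-yl)phenoxy]phenyl}ethenyl)oxy]-4-methoxybenzaldehyde
Conditions: CuI (10 mol%), picolinic acid (20 mol%), K3PO4 (2 equiv), DMSO, 90 °C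
Reagents that add atoms: none
Why: Ullmann diaryl ether coupling of the only free phenol with the aryl iodide under ligand-accelerated copper catalysis, conditions that are basic and anhydrous and should therefore leave the enol ether, the non-enolisable aldehyde and the flavone intact.

Step 8
Reactants: 12 2-(benzyloxy)-6-[(1-{4-[2-(benzyloxy)-5-(5,7-bis(benzyloxy)-4-oxo-4H-chromen-2-yl)phenoxy]phenyl}ethenyl)oxy]-4-methoxybenzaldehyde
Product: 13 (2S)-5-(benzyloxy)-2-{4-[2-(benzyloxy)-5-(5,7-bis(benzyloxy)-4-oxo-4H-chromen-2-yl)phenoxy]phenyl}-7-methoxy-2,3-dihydro-4H-chromen-4-one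
Conditions: [Rh(cod)Cl]2 (5 mol%), DTBM-SEGPHOS (10 mol%, one enantiomer, selected for the (2S)-flavanone), Na[B(3,5-(CF3)2C6H3)4] (10 mol%), degassed 1,4-dioxane, 60–80 °C
Reagents that add atoms: none
Why: Proposed new method: cationic monovalent rhodium should insert into the formyl C–H bond of 12 to give a trivalent acyl rhodium hydride, the tethered 1,1-disubstituted enol ether should then insert into Rh–H with the hydride going to the carbon that bears O1 and ring B (C2) and rhodium to the terminal CH2, and C–C reductive elimination from the resulting seven-membered acyl alkyl rhodacycle should form the CH2–C(=O) bond. The closest known reaction type is the rhodium/bisphosphine-catalysed enantioselective endo hydroacylation of 1,1-disubstituted alkenes in ortho-allylbenzaldehydes (to 3-substituted tetralones) and in 2-(1-substituted vinyl)benzaldehydes (to 3-substituted indanones); the oxygen-tethered aryl enol ether used here is the substrate class not yet shown. Ring C closes in a formal 6-endo-trig mode. The only new stereocentre, C2, is set by the chiral bisphosphine, which should discriminate the two enantiotopic faces of the enol ether in the hydride insertion and reductive elimination sequence, 2S being the required sense. The step needs endo over exo regioselectivity (the exo path would give a 2-aryl-2-methylbenzofuran-3-one through a tertiary alkyl rhodium) and cyclisation faster than decarbonylation; the 1,1-disubstitution of the alkene, the short oxygen tether that holds the alkene at the metal and the benzyl cap on the second ortho oxygen (no competing phenoxide chelate) should secure both, while the trisubstituted, untethered flavone C2=C3 bond should not compete.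

Step 9
Reactants: 13 (2S)-5-(benzyloxy)-2-{4-[2-(benzyloxy)-5-(5,7-bis(benzyloxy)-4-oxo-4H-chromen-2-yl)phenoxy]phenyl}-7-methoxy-2,3-dihydro-4H-chromen-4-one
Product: 14 (2S)-2-{4-[5-(5,7-dihydroxy-4-oxo-4H-chromen-2-yl)-2-hydroxyphenoxy]phenyl}-5-hydroxy-7-methoxy-2,3-dihydro-4H-chromen-4-one (CNP0161794.1)
Conditions: H2 (1 atm), Pd/C (10 wt%), EtOAc/THF/MeOH, rt
Reagents that add atoms: none
Why: Heterogeneous catalytic hydrogenolysis of the four benzyl aryl ethers under neutral conditions, which should leave the base-sensitive C2 stereocentre, the chelated aryl ketone, the flavone and the methyl ether untouched.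

Compound list
1 | 2,6-dihydroxy-4-methoxybenzaldehyde | COc1cc(O)c(C=O)c(O)c1 | starting material
2 | 2-(benzyloxy)-6-hydroxy-4-methoxybenzaldehyde | COc1cc(O)c(C=O)c(OCc2ccccc2)c1 | intermediate
3 | 2-bromo-1-(4-iodophenyl)ethan-1-one | O=C(CBr)c1ccc(I)cc1 | starting material
4 | racemic 2-bromo-1-(4-iodophenyl)ethan-1-ol | OC(CBr)c1ccc(I)cc1 | intermediate
5 | racemic 2-(benzyloxy)-6-[2-bromo-1-(4-iodophenyl)ethoxy]-4-methoxybenzaldehyde | COc1cc(OCc2ccccc2)c(C=O)c(OC(CBr)c2ccc(I)cc2)c1 | intermediate
6 | 2-(benzyloxy)-6-{[1-(4-iodophenyl)ethenyl]oxy}-4-methoxybenzaldehyde | COc1cc(OCc2ccccc2)c(C=O)c(OC(=C)c2ccc(I)cc2)c1 | intermediate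
7 | 1-[2,4-bis(benzyloxy)-6-hydroxyphenyl]ethan-1-one | CC(=O)c1c(O)cc(OCc2ccccc2)cc1OCc1ccccc1 | starting material
8 | 4-(benzyloxy)-3-hydroxybenzaldehyde | O=Cc1ccc(OCc2ccccc2)c(O)c1 | starting material
9 | (E)-1-[2,4-bis(benzyloxy)-6-hydroxyphenyl]-3-[4-(benzyloxy)-3-hydroxyphenyl]prop-2-en-1-one | O=C(/C=C/c1ccc(OCc2ccccc2)c(O)c1)c1c(O)cc(OCc2ccccc2)cc1OCc1ccccc1 | intermediate
10 | racemic 5,7-bis(benzyloxy)-2-[4-(benzyloxy)-3-hydroxyphenyl]-2,3-dihydro-4H-chromen-4-one (not isolated) | O=C1CC(c2ccc(OCc3ccccc3)c(O)c2)Oc2cc(OCc3ccccc3)cc(OCc3ccccc3)c12 | intermediate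
11 | 5,7-bis(benzyloxy)-2-[4-(benzyloxy)-3-hydroxyphenyl]-4H-chromen-4-one | O=c1cc(-c2ccc(OCc3ccccc3)c(O)c2)oc2cc(OCc3ccccc3)cc(OCc3ccccc3)c12 | intermediate
12 | 2-(benzyloxy)-6-[(1-{4-[2-(benzyloxy)-5-(5,7-bis(benzyloxy)-4-oxo-4H-chromen-2-yl)phenoxy]phenyl}ethenyl)oxy]-4-methoxybenzaldehyde | COc1cc(OCc2ccccc2)c(C=O)c(OC(=C)c2ccc(Oc3cc(-c4cc(=O)c5c(OCc6ccccc6)cc(OCc6ccccc6)cc5o4)ccc3OCc3ccccc3)cc2)c1 | intermediate
13 | (2S)-5-(benzyloxy)-2-{4-[2-(benzyloxy)-5-(5,7-bis(benzyloxy)-4-oxo-4H-chromen-2-yl)phenoxy]phenyl}-7-methoxy-2,3-dihydro-4H-chromen-4-one | COc1cc(OCc2ccccc2)c2c(c1)O[C@H](c1ccc(Oc3cc(-c4cc(=O)c5c(OCc6ccccc6)cc(OCc6ccccc6)cc5o4)ccc3OCc3ccccc3)cc1)CC2=O | intermediate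
14 | (2S)-2-{4-[5-(5,7-dihydroxy-4-oxo-4H-chromen-2-yl)-2-hydroxyphenoxy]phenyl}-5-hydroxy-7-methoxy-2,3-dihydro-4H-chromen-4-one (CNP0161794.1) | COc1cc(O)c2c(c1)O[C@H](c1ccc(Oc3cc(-c4cc(=O)c5c(O)cc(O)cc5o4)ccc3O)cc1)CC2=O | target

Total step count: 9 steps.
Longest linear sequence: 6 steps (steps 1 or 2, then 3, 4, 7, 8, 9).

Steps most likely to fail

Step 8 (carries the new-method label). The acyl rhodium hydride may lose carbon monoxide before the alkene inserts, the insertion may take the exo course to the five-membered ketone, or the two faces of the enol ether may be poorly discriminated. The fallback uses known chemistry, sets out from 12 and comes back at 13. Thiol-catalysed radical hydroacylation (tert-dodecanethiol, 1,1'-azobis(cyclohexanecarbonitrile), PhCl, 100 °C) should generate the aroyl radical by hydrogen abstraction from the formyl group. This radical should close 6-endo on the terminal CH2 of the enol ether, and the benzylic, oxygen-stabilised C2 radical is then reduced by the thiol. The product would be the racemic protected flavanone F1, with the same CH2–C(=O) bond formed by ring closure. Resolution on a cellulose tris(3,5-dimethylphenylcarbamate) stationary phase would deliver 13. The unwanted (2R)-enantiomer F2 would be racemised back to F1 with a catalytic amine base (DBU, toluene) and resolved again.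

Step 7. Carbon–oxygen bond formation at the ortho-benzyloxy phenol may be slow, so that hydrodeiodination of the aryl iodide and base-induced degradation of the formyl enol ether partner take over. The fallback sets out from 6 and comes back at 12, and replaces the halide/phenoxide coupling by an oxidative coupling that needs no strong base or heat. Miyaura borylation (B2pin2, Pd(dppf)Cl2, KOAc, 1,4-dioxane, 80 °C) should give the pinacol boronate F3. Chan–Lam etherification of F3 with phenol 11, mediated by divalent copper (Cu(OAc)2, pyridine, B(OH)3, 4 Å molecular sieves, MeCN, air, rt), should then give 12.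

Step 9. Hydrogenolysis may run on to saturation of the flavone C2=C3 bond or to reductive opening of the benzylic C2–O1 bond of the flavanone, or stop short of the fourth benzyl group. The fallback sets out from 13 and comes back at 14, and is non-reductive: Lewis-acid debenzylation with BCl3 and pentamethylbenzene in CH2Cl2 at −78 °C, in which the arene traps the benzyl cations. The 7-methoxy group, which is not peri to a carbonyl, should survive at this temperature, and no base touches C2. No new compound arises (F0).

Further compounds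
F1 | step 8 | racemic 5-(benzyloxy)-2-{4-[2-(benzyloxy)-5-(5,7-bis(benzyloxy)-4-oxo-4H-chromen-2-yl)phenoxy]phenyl}-7-methoxy-2,3-dihydro-4H-chromen-4-one | COc1cc(OCc2ccccc2)c2c(c1)OC(c1ccc(Oc3cc(-c4cc(=O)c5c(OCc6ccccc6)cc(OCc6ccccc6)cc5o4)ccc3OCc3ccccc3)cc1)CC2=O
F2 | step 8 | (2R)-5-(benzyloxy)-2-{4-[2-(benzyloxy)-5-(5,7-bis(benzyloxy)-4-oxo-4H-chromen-2-yl)phenoxy]phenyl}-7-methoxy-2,3-dihydro-4H-chromen-4-one | COc1cc(OCc2ccccc2)c2c(c1)O[C@@H](c1ccc(Oc3cc(-c4cc(=O)c5c(OCc6ccccc6)cc(OCc6ccccc6)cc5o4)ccc3OCc3ccccc3)cc1)CC2=O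
F3 | step 7 | 2-(benzyloxy)-4-methoxy-6-({1-[4-(4,4,5,5-tetramethyl-1,3,2-dioxaborolan-2-yl)phenyl]ethenyl}oxy)benzaldehyde | COc1cc(OCc2ccccc2)c(C=O)c(OC(=C)c2ccc(B3OC(C)(C)C(C)(C)O3)cc2)c1
F0 | step 9 | none | none
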